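Locants are atom positions in the target SMILES. The route rests on cutting C5–C10 and O9–C10: once C6 is a ketone, the pyran (C5, C6, C7, C8, O9, C10) is a 2,2-disubstituted chromanone-type ring whose quaternary C10 also belongs to the nine-membered carbocycle. A single amine-mediated aldol condensation/oxa-Michael cascade therefore closes both rings and sets C5 and C10. Its precursor is a C7-acyl filicinic acid C31 methyl ether whose acyl chain is ring-opened caryophyllene: the trans-cyclobutane, the exocyclic methylene and a terminal C10 methyl ketone. Afterwards C6 is deoxygenated, the ether cleaved and C25 isobutyrylated.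

Key step: step 9

Remark: precursor 15 and product 17 of the key step map atom for atom onto the target; C5 is R in 17 and S in the target only because the CIP priorities change, and C14 (R) and C15 (S) come unchanged from commercial (1R,4E,9S)-(−)-β-caryophyllene.
Remark: the enolised dienone rings are drawn as one of several interconverting tautomers.

Step 1
Reactants: 1 (−)-β-caryophyllene
Product: 3 4-[(1S,2R)-3,3-dimethyl-2-(3-oxobutyl)cyclobutyl]pent-4-enal, via secondary ozonide 2 (not isolated)
Conditions: O3 (1.0 equiv, metered as a saturated CH2Cl2 solution), CH2Cl2, −78 °C; then PPh3, −78 °C to rt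
Reagents that add atoms: ozone, O=[O+][O-]
Why: Chemoselective ozonolysis with reductive work-up should cleave only the strained E-trisubstituted endocyclic alkene, which adds ozone far faster than the 1,1-disubstituted exocyclic alkene when ozone is limiting; the cyclobutane centres are untouched.

Step 2
Reactants: 3 4-[(1S,2R)-3,3-dimethyl-2-(3-oxobutyl)cyclobutyl]pent-4-enal; 4 (methoxymethyl)triphenylphosphonium chloride
Product: 5 1-methoxy-5-[(1S,2R)-3,3-dimethyl-2-(3-oxobutyl)cyclobutyl]hexa-1,5-diene (E/Z mixture of the enol ether)
Conditions: 4 (1.05 equiv), KN(SiMe3)2 (1.0 equiv), THF, −78 °C; then 3, −78 to −40 °C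
Reagents that add atoms: (methoxymethyl)triphenylphosphonium chloride, COC[P+](c1ccccc1)(c1ccccc1)c1ccccc1.[Cl-]
Why: Wittig methoxymethylenation with the ylide as limiting reagent at low temperature should take the aldehyde in preference to the methyl ketone and adds the carbon that becomes C6.

Step 3
Reactants: 5 1-methoxy-5-[(1S,2R)-3,3-dimethyl-2-(3-oxobutyl)cyclobutyl]hexa-1,5-diene
Product: 6 5-[(1S,2R)-3,3-dimethyl-2-(3-oxobutyl)cyclobutyl]hex-5-enal
Conditions: 1 M HCl, THF, 0 °C to rt
Reagents that add atoms: water, O
Why: Acid hydrolysis of the enol ether (C-protonation, hydration, loss of methanol) is far faster than protonation of the isolated exocyclic alkene, so the homologous aldehyde should form without touching the alkene or the cyclobutane.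

Step 4
Reactants: 6 5-[(1S,2R)-3,3-dimethyl-2-(3-oxobutyl)cyclobutyl]hex-5-enal
Product: 7 5-[(1S,2R)-3,3-dimethyl-2-(3-oxobutyl)cyclobutyl]hex-5-enoic acid
Conditions: NaClO2, NaH2PO4, 2-methylbut-2-ene, t-BuOH/H2O, 0 °C to rt
Reagents that add atoms: sodium chlorite, [Na+].[O-]Cl=O
Why: Pinnick oxidation converts the aldehyde into the acid while 2-methylbut-2-ene scavenges hypochlorous acid, so the alkene and the ketone should survive.

Step 5
Reactants: 8 2',4',6'-trihydroxyacetophenone; 9 iodomethane
Product: 10 acetylfilicinic acid (2-acetyl-3,5-dihydroxy-4,4-dimethylcyclohexa-2,5-dien-1-one)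
Conditions: NaOMe (3 equiv), MeI (2.2 equiv), MeOH, 0 °C to rt; then aq. HCl
Reagents that add atoms: iodomethane, CI
Why: Dearomatising double C-methylation of the acylphloroglucinol anion, in which the mono-methylated anion is alkylated again at the same ring carbon, is the established entry to acylfilicinic acids.

Step 6
Reactants: 10 acetylfilicinic acid
Product: 11 filicinic acid (3,5-dihydroxy-4,4-dimethylcyclohexa-2,5-dien-1-one)
Conditions: 6 M HCl (aq), reflux
Reagents that add atoms: none
Why: Acid-mediated retro-Claisen deacylation of the β-triketone (water adds to the exocyclic carbonyl and the vinylogous acid leaves) is a known way to unmask such triketone cores.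

Step 7
Reactants: 11 filicinic acid; 12 methanol
Product: 13 filicinic acid C31 methyl ether (5-hydroxy-3-methoxy-6,6-dimethylcyclohexa-2,4-dien-1-one)
Conditions: MeOH, TsOH·H2O (5 mol %), 3 Å MS, rt
Reagents that add atoms: methanol, CO
Why: Acid-catalysed enol etherification (vinylogous Fischer esterification) should occur at C31, the only oxygen-bearing ring carbon not flanked by the quaternary C20, as 4,4-dimethylcyclohexane-1,3-dione is etherified at the carbonyl remote from its quaternary carbon; the ether is symmetric, so both flanking CH carbons are the same nucleophile in step 8.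

Step 8
Reactants: 7 5-[(1S,2R)-3,3-dimethyl-2-(3-oxobutyl)cyclobutyl]hex-5-enoic acid; 13 filicinic acid C31 methyl ether
Product: 15 4-{5-[(1S,2R)-3,3-dimethyl-2-(3-oxobutyl)cyclobutyl]hex-5-enoyl}-5-hydroxy-3-methoxy-6,6-dimethylcyclohexa-2,4-dien-1-one, via enol ester 14 (not isolated)
Conditions: DCC (1.2 equiv), DMAP (1.5 equiv), CH2Cl2, 0 °C to rt
Reagents that add atoms: none
Why: Steglich O-acylation of the enol followed by DMAP-mediated O-to-C acyl migration (Fries-type rearrangement of a 1,3-dione enol ester) should give the chelated C7-acyl compound, and the symmetric nucleophile allows only one C-acyl product.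

Step 9
Reactants: 15 C7-acyl filicinic acid C31 methyl ether (seco-caryophyllene chain, C10 methyl ketone)
Product: 17 tetracyclic pyranone (5R,10R,14R,15S; C6 ketone; C31 methyl ether; C25–H), via ring-opened enone 16 (not isolated)
Conditions: pyrrolidine (2.2 equiv), 4 Å MS, MeCN (0.005 M, slow addition of 15), 60 °C
Reagents that add atoms: none
Why: Proposed new method: pyrrolidine should be held in part as the salt of the acidic C8 enol and in part convert the C10 methyl ketone into its iminium ion, which is attacked by C5 (the methylene alpha to the chelated C6 carbonyl, as its enol or dienamine) in a Mannich-type step; loss of pyrrolidine gives enone 16 and the C8 hydroxyl then adds to C10. The closest known reaction is the intermolecular Kabbe chromanone synthesis from 2-hydroxyaryl ketones and ketones, which has not been applied to a β-triketone enol or used to close a medium ring. The nine-membered carbocycle closes in a 9-exo-trig aldol-type mode (C5 onto the C10 carbonyl or iminium carbon) and the pyranone in a 6-endo-trig oxa-Michael mode (O9 onto C10 of the C5=C10 enone). C10 is set in the reversible oxa-Michael step and C5 by protonation next to the C6 ketone, so both can equilibrate, and the trans-cyclobutane centres C14 and C15, the only bias, should steer the mixture to the trans-fused isomer with H-5 and the C10 methyl anti. The step needs O8 and not O32 to close the ring and C5 and not C11 or C12 to act as nucleophile: the C31 methyl ether leaves O8 as the only free enol oxygen, only condensation at C5 gives an enone that a six-membered oxa-Michael closure can trap, and sieves with high dilution pull the reversible sequence forward and suppress oligomers.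

Step 10
Reactants: 17 tetracyclic pyranone
Product: 18 C6 carbinol (5S,10R,14R,15S; both C6 epimers; used crude)
Conditions: NaBH4, CeCl3·7H2O, MeOH/THF, −40 to 0 °C
Reagents that add atoms: none
Why: Luche 1,2-reduction of the dihydropyranone carbonyl should spare the C23 carbonyl, which is flanked by the quaternary C20 and deactivated as a doubly vinylogous ester; the C6 carbinol centre is removed in the next step.

Step 11
Reactants: 18 C6 carbinol
Product: 19 tetracyclic C31 methyl ether with C6 methylene (5S,10R,14R,15S)
Conditions: Et3SiH (10 equiv), BF3·OEt2 (2 equiv), CH2Cl2, −78 to −40 °C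
Reagents that add atoms: none
Why: Ionic hydrogenation: BF3 ionises the vinylogous hemiacetal-type allylic alcohol to an alkoxyallyl cation that the silane, in large excess, should reduce at the secondary C6 terminus and not at C8, which is fully substituted and flanked by C20, restoring the conjugated enol ether without touching C5 or C10.

Step 12
Reactants: 19 tetracyclic C31 methyl ether
Product: 20 tetracyclic vinylogous acid (C31–OH, C25–H; 5S,10R,14R,15S)
Conditions: LiCl (5 equiv), DMF, 130 °C; then 1 M HCl
Reagents that add atoms: none
Why: Krapcho-type SN2 demethylation: chloride attacks the methyl group and the stabilised 1,3-dione enolate leaves, while the tertiary O9–C10 ether and the alkene cannot react in this way.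

Step 13
Reactants: 20 tetracyclic vinylogous acid; 21 isobutyryl chloride
Product: 23 target CNP0497637.2, via enol isobutyrate 22 (not isolated)
Conditions: i-PrCOCl (1.1 equiv), Et3N (2.5 equiv), DMAP (0.5 equiv), CH2Cl2, 0 °C to rt; then 1 M HCl
Reagents that add atoms: isobutyryl chloride, CC(C)C(=O)Cl
Why: O-acylation of the cyclic 1,3-dione enol and DMAP-catalysed enol ester to C-acyl rearrangement, the standard route to 2-acyl-1,3-diones, should place the isobutyryl group on C25, the only hydrogen-bearing carbon between the two oxygens, and the product is held as the chelated triketone enol.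

Compound list
1 | (−)-β-caryophyllene, (1R,4E,9S)-4,11,11-trimethyl-8-methylidenebicyclo[7.2.0]undec-4-ene | C=C1CC/C=C(\C)CC[C@@H]2[C@@H]1CC2(C)C | starting material
2 | secondary ozonide of 1 (1,2,4-trioxolane across C5/C10, mixture at the ozonide carbons) | C=C1CCC2OOC(C)(O2)CC[C@@H]3[C@@H]1CC3(C)C | intermediate (not isolated)
3 | 4-[(1S,2R)-3,3-dimethyl-2-(3-oxobutyl)cyclobutyl]pent-4-enal | O=CCCC(=C)[C@H]1CC(C)(C)[C@@H]1CCC(C)=O | intermediate
4 | (methoxymethyl)triphenylphosphonium chloride | COC[P+](c1ccccc1)(c1ccccc1)c1ccccc1.[Cl-] | starting material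
5 | 1-methoxy-5-[(1S,2R)-3,3-dimethyl-2-(3-oxobutyl)cyclobutyl]hexa-1,5-diene (E/Z mixture) | COC=CCCC(=C)[C@H]1CC(C)(C)[C@@H]1CCC(C)=O | intermediate
6 | 5-[(1S,2R)-3,3-dimethyl-2-(3-oxobutyl)cyclobutyl]hex-5-enal | O=CCCCC(=C)[C@H]1CC(C)(C)[C@@H]1CCC(C)=O | intermediate
7 | 5-[(1S,2R)-3,3-dimethyl-2-(3-oxobutyl)cyclobutyl]hex-5-enoic acid | OC(=O)CCCC(=C)[C@H]1CC(C)(C)[C@@H]1CCC(C)=O | intermediate
8 | 2',4',6'-trihydroxyacetophenone | CC(=O)c1c(O)cc(O)cc1O | starting material
9 | iodomethane | CI | starting material
10 | acetylfilicinic acid, 2-acetyl-3,5-dihydroxy-4,4-dimethylcyclohexa-2,5-dien-1-one | CC(=O)C1=C(O)C(C)(C)C(O)=CC1=O | intermediate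
11 | filicinic acid, 3,5-dihydroxy-4,4-dimethylcyclohexa-2,5-dien-1-one | CC1(C)C(O)=CC(=O)C=C1O | intermediate
12 | methanol | CO | starting material
13 | filicinic acid C31 methyl ether, 5-hydroxy-3-methoxy-6,6-dimethylcyclohexa-2,4-dien-1-one | COC1=CC(=O)C(C)(C)C(O)=C1 | intermediate
14 | enol ester of 13 with acid 7 (O8-acyl) | COC1=CC(=O)C(C)(C)C(OC(=O)CCCC(=C)[C@H]2CC(C)(C)[C@@H]2CCC(C)=O)=C1 | intermediate (not isolated)
15 | 4-{5-[(1S,2R)-3,3-dimethyl-2-(3-oxobutyl)cyclobutyl]hex-5-enoyl}-5-hydroxy-3-methoxy-6,6-dimethylcyclohexa-2,4-dien-1-one (key-step precursor) | COC1=CC(=O)C(C)(C)C(O)=C1C(=O)CCCC(=C)[C@H]1CC(C)(C)[C@@H]1CCC(C)=O | intermediate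
16 | ring-opened enone: C5=C10 cyclononene acyl filicinic acid methyl ether (alkene geometry open) | COC1=CC(=O)C(C)(C)C(O)=C1C(=O)C1=C(C)CC[C@@H]2[C@H](CC2(C)C)C(=C)CC1 | intermediate (not isolated)
17 | tetracyclic pyranone, (5R,10R,14R,15S), C6 ketone, C31 methyl ether, C25–H (key-step product) | C=C1CC[C@H]2C(=O)C3=C(O[C@]2(C)CC[C@@H]2[C@@H]1CC2(C)C)C(C)(C)C(=O)C=C3OC | intermediate
18 | C6 carbinol of 17, (5S,10R,14R,15S), both C6 epimers | C=C1CC[C@H]2C(O)C3=C(O[C@]2(C)CC[C@@H]2[C@@H]1CC2(C)C)C(C)(C)C(=O)C=C3OC | intermediate
19 | tetracyclic C31 methyl ether with C6 methylene, (5S,10R,14R,15S) | C=C1CC[C@H]2CC3=C(O[C@]2(C)CC[C@@H]2[C@@H]1CC2(C)C)C(C)(C)C(=O)C=C3OC | intermediate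
20 | tetracyclic vinylogous acid (C31–OH, C25–H), (5S,10R,14R,15S) | C=C1CC[C@H]2CC3=C(O[C@]2(C)CC[C@@H]2[C@@H]1CC2(C)C)C(C)(C)C(=O)C=C3O | intermediate
21 | isobutyryl chloride (2-methylpropanoyl chloride) | CC(C)C(=O)Cl | starting material
22 | enol isobutyrate of 20 (O32-acyl) | C=C1CC[C@H]2CC3=C(O[C@]2(C)CC[C@@H]2[C@@H]1CC2(C)C)C(C)(C)C(=O)C=C3OC(=O)C(C)C | intermediate (not isolated)
23 | CNP0497637.2, (5S,10R,14R,15S), C25 isobutyryl, C31–OH | C=C1CC[C@H]2CC3=C(O[C@]2(C)CC[C@@H]2[C@@H]1CC2(C)C)C(C)(C)C(=O)C(C(=O)C(C)C)=C3O | target

Total step count: 13. Longest linear sequence: 10 steps (from 1: steps 1–4 and 8–13).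

Steps most likely to fail

Step 9. The medium-ring aldol closure may not compete with intermolecular condensation, or its equilibrium may lie on the open side. Pyrrolidine may also exchange the C31 methyl enol ether, and the equilibration may settle on another C5/C10 diastereomer. The fallback uses known chemistry, sets out from 13 and 1, and returns at 19, bypassing steps 8–11. Ether 13 is heated with paraformaldehyde and NaOAc in AcOH at 80 °C in the presence of an excess of 1. Knoevenagel condensation at the ring CH should give the o-quinone methide F1, whose only heterodiene is C6=C7–C8=O9 because C31 is etherified. F1 is trapped in an inverse-demand hetero-Diels–Alder reaction by the strained endocyclic alkene of 1, with O9 going to the more substituted C10 and C6 to C5. Suprafacial addition to the E-alkene fixes H-5 and the C10 methyl anti, and attack on the exposed face of the major conformer, as in epoxidation of 1, should give the (5S,10R) isomer; the other diastereomer would be removed by chromatography.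

Step 11. The silane may capture the alkoxyallyl cation at C8 instead of C6, or the exocyclic alkene may trap the cation in a Prins-type closure. The fallback sets out from 18 and returns at 19 by a radical deoxygenation (Barton–McCombie). Carbinol 18 is converted with NaH, CS2 and iodomethane 9 in THF at 0 °C into xanthate F2. F2 is reduced with Bu3SnH and AIBN in toluene at 80 °C. The delocalised allylic radical should take hydrogen at the less hindered C6 terminus and keep the conjugated enol ether.

Step 7. Etherification may occur at the hindered oxygen next to C20 or twice, giving the wrong or a mixed nucleophile for step 8. The fallback sets out from methanol 12 and iodomethane 9 and returns at 13, fixing the ether oxygen before the ring is dearomatised. Purchased phloroglucinol (Oc1cc(O)cc(O)c1) is mono-etherified with 12 and dry HCl to 5-methoxyresorcinol F3. F3 is then C-methylated twice at C2, the carbon between the two hydroxyl groups, with NaOMe and 9 in MeOH. In this way the methoxy group necessarily sits para to the new quaternary carbon.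

Further compounds
F1 | step 9 | 5-methoxy-2,2-dimethyl-6-methylidenecyclohex-4-ene-1,3-dione (o-quinone methide, not isolated) | C=C1C(=O)C(C)(C)C(=O)C=C1OC
F2 | step 11 | S-methyl xanthate of carbinol 18 (both C6 epimers) | C=C1CC[C@H]2C(OC(=S)SC)C3=C(O[C@]2(C)CC[C@@H]2[C@@H]1CC2(C)C)C(C)(C)C(=O)C=C3OC
F3 | step 7 | 5-methoxyresorcinol | COc1cc(O)cc(O)c1
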